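**Retrosynthetic overview**

- The target is a bicyclo[2.2.2]oct-2-ene (bridgeheads C4' and C7'; bridges C3a'=C7a', C5'–C6' and C6–C7). Of its four exocyclic carbons C1', C3', C5 and C7a, the last two lie syn to the C5'–C6' bridge and the C6' oxygen is turned towards C1', so the four carbons are the carboxyls of a meso tetraacid.
- Last disconnections: both Z-butylidene C=C bonds (one twofold vinylogous aldol–elimination on a bis-butenolide); lactone A through C1–C7a (carbonylation of an enol triflate) and reduction of C3; ring A through C3a–C7a (Dieckmann) and C4–C5 (Giese addition).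
- Lactone B comes from the bridged lactone by acyl transfer from O–C6' to O–C3', coupled to a selenoxide elimination across C3a'–C7a'.
- C5 and C7a are told apart by hydride opening of the C6–C7 anhydride away from the C5' iodine; all stereocentres come from one desymmetrising iodolactonisation (C6'–O bond) of the meso tetraacid.
- Ring order: cage (purchased) → bridged γ-lactone → fused γ-lactone on C6–C7 (opened later) → ring A → lactone B → lactone A.

Key step: step 2

Remark: labels follow the phthalide numbering of the target with primes on the hydroxylated half (ring A = C3a–C4–C5–C6–C7–C7a; lactones A and B = the unprimed and primed butenolides). The sense of induction in step 2 is not asserted; of the pseudo-enantiomers (DHQ)2PHAL and (DHQD)2PHAL, the one that forms 4 rather than the mirror-image lactone would be taken.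

**Route**

Step 1
Reactants: 1 bicyclo[2.2.2]oct-7-ene-2,3,5,6-tetracarboxylic dianhydride
Product: 2 meso bicyclo[2.2.2]oct-7-ene-2,3,5,6-tetracarboxylic acid (all carboxyls syn to the alkene)
Conditions: H2O, 90 °C
Reagents that add atoms: water O
Why: Hydrolysis of a cyclic anhydride; no stereocentre is touched and the cis, alkene-syn arrangement of the four carboxyls is kept.

Step 2
Reactants: 2 meso tetraacid; 3 N-iodosuccinimide
Product: 4 iodolactone triacid (γ-lactone C1'(=O)–O–C6'; iodine on C5' anti to the lactone oxygen; free acids C3', C5 and C7a)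
Conditions: NIS (1.1 equiv), (DHQ)2PHAL or (DHQD)2PHAL (hydroquinine or hydroquinidine 1,4-phthalazinediyl diether, 10 mol %, whichever pseudo-enantiomer delivers 4), THF/CHCl3 (1:4), −40 °C, dark
Reagents that add atoms: none
Why: Proposed new method: the quinuclidine nitrogen of the catalyst deprotonates one carboxyl and holds it as a chiral ion pair while NIS, activated by hydrogen bonding to the protonated catalyst, transfers iodine to the single alkene, and the iodiranium ion is then opened anti by that carboxylate. The closest known reactions are the cinchona-alkaloid-catalysed enantioselective halolactonisations of unsaturated acids, including desymmetrising variants, and the racemic iodolactonisation of endo-bicyclo[2.2.2]oct-5-ene-2-carboxylic acids, which closes the same bridged lactone. The γ-lactone closes 5-exo-trig, the carboxyl on C7a' reaching only the alkene carbon C6' that shares the bridgehead C7' with it. C6' (oxygen on the side of the lactone bridge) and C5' (iodine anti, towards the C6–C7 bridge) are set by the anti addition across the rigid alkene, and the six cage carbons C4', C7', C6, C7, C3a' and C7a', already cis-related in the meso acid, become fixed in the absolute sense by the choice of carboxyl, which is under catalyst control. Only the choice between the two enantiotopic pairs of carboxyls is needed; site, ring size and the pairing of alkene face with nucleophile are secured by the cage, since all four carboxyls are syn to the alkene and the two members of each pair are homotopic and give the same lactone.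

Step 3
Reactants: 4 iodolactone triacid
Product: 6 iodo bis-lactone acid (new fused γ-lactone C7a(=O)–O–C5H2; C3' acid free), via anhydride trifluoroacetate 5 (not isolated)
Conditions: (CF3CO)2O, CH2Cl2, 0 → 23 °C; concentrate; NaBH4, THF, 0 °C; then 1 M HCl
Reagents that add atoms: none
Why: Cyclic anhydride formation, then NaBH4 reduction of the anhydride to a γ-lactone: hydride should enter at the C5 carbonyl because the C7a carbonyl sits directly under the C5'–I bond, while the mixed anhydride at C3' is cleaved at the trifluoroacetyl carbon and returns the acid; no stereocentre changes.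

Step 4
Reactants: 6 iodo bis-lactone acid
Product: 7 bis-lactone acid (C5' is CH2)
Conditions: Bu3SnH, AIBN (cat.), PhMe, 80 °C
Reagents that add atoms: none
Why: Radical chain dehalogenation of the secondary iodide; only the C5' stereocentre is removed.

Step 5
Reactants: 7 bis-lactone acid
Product: 9 aldehyde bis-lactone (C3' is CHO), via acid chloride 8 (not isolated)
Conditions: (COCl)2, DMF (cat.), CH2Cl2, 0 → 23 °C; concentrate; LiAlH(OtBu)3 (1.05 equiv), THF, −78 °C
Reagents that add atoms: none
Why: Acid chloride formation and partial reduction with the hindered hydride LiAlH(OtBu)3, which stops at the aldehyde at −78 °C and spares both lactones; C3a' keeps its configuration under these non-basic conditions and is reset in step 13 in any case.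

Step 6
Reactants: 9 aldehyde bis-lactone
Product: 10 dimethyl acetal bis-lactone
Conditions: HC(OMe)3, PPTS (cat.), MeOH, 23 °C
Reagents that add atoms: trimethyl orthoformate COC(OC)OC; methanol CO
Why: Acid-catalysed acetalisation with the orthoformate as water scavenger; both γ-lactones are inert at room temperature.

Step 7
Reactants: 10 dimethyl acetal bis-lactone
Product: 12 selenide methyl ester (C5H2–SePh on C6; C7a methyl ester on C7), via sodium carboxylate 11 (not isolated)
Conditions: PhSeNa, DMF, 110 °C; then MeI, 23 °C
Reagents that add atoms: sodium benzeneselenolate [Na+].[Se-]c1ccccc1; iodomethane CI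
Why: SN2 opening of the fused γ-lactone at its primary O–CH2 carbon (C5) by the soft selenolate, then O-methylation of the carboxylate; the bridged lactone carries only a hindered secondary cage carbon on oxygen and should not open.

Step 8
Reactants: 12 selenide methyl ester; 13 tert-butyl acrylate
Product: 14 diester (C6–C5H2–C4H2–C3aH2–C3O2tBu chain; C7a methyl ester)
Conditions: Bu3SnH (slow addition), AIBN (cat.), PhH, 80 °C
Reagents that add atoms: none
Why: Giese addition: the primary C5 radical from the selenide adds to the acrylate terminus and the adduct radical is reduced by Bu3SnH; no stereocentre is formed.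

Step 9
Reactants: 14 diester
Product: 15 β-keto ester (ring A closed; C7a ketone, CO2tBu on C3a)
Conditions: LiN(SiMe3)2 (2.3 equiv), THF, −78 → 0 °C; then AcOH
Reagents that add atoms: none
Why: Dieckmann condensation: the chain CH2 next to the tert-butyl ester is deprotonated in preference to the hindered tertiary C7–H and closes the six-membered ring on the C7a methyl ester (the tert-butyl ester is a poor electrophile for the reverse mode); the ring can only be cis-fused on the eclipsed C6–C7 bridge, so C7 stays as set, and C3a is an enolisable centre removed in step 10.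

Step 10
Reactants: 15 β-keto ester
Product: 16 enol triflate (C7a–OTf, C7a=C3a)
Conditions: NaH, THF, 0 °C; then PhNTf2, 23 °C
Reagents that add atoms: N-phenylbis(trifluoromethanesulfonimide) O=S(=O)(N(c1ccccc1)S(=O)(=O)C(F)(F)F)C(F)(F)F
Why: O-Triflation of the β-keto ester enolate, which gives the conjugated enol triflate with the C7a=C3a double bond.

Step 11
Reactants: 16 enol triflate; 17 carbon monoxide
Product: 18 ring A diester (C1 methyl ester on C7a, C3 tert-butyl ester on C3a)
Conditions: CO (1 atm), Pd(OAc)2 (5 mol %), dppp (6 mol %), Et3N, MeOH/DMF, 70 °C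
Reagents that add atoms: methanol CO
Why: Alkoxycarbonylation of a vinyl triflate: oxidative addition to zerovalent palladium, CO insertion and methanolysis of the acyl complex place C1 on C7a.

Step 12
Reactants: 18 ring A diester
Product: 19 aldehyde diester (C3' is CHO again)
Conditions: PPTS (cat.), acetone/H2O (9:1), 50 °C
Reagents that add atoms: water O
Why: Mild acid hydrolysis of the dimethyl acetal; the tert-butyl ester and the lactone are stable to PPTS.

Step 13
Reactants: 19 aldehyde diester
Product: 20 α-phenylseleno aldehyde (SePh on C3a', on the face turned to the C6–C7 bridge)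
Conditions: PhSeCl, EtOAc, 23 °C
Reagents that add atoms: benzeneselenenyl chloride Cl[Se]c1ccccc1
Why: α-Selenenylation of an aldehyde through its enol; PhSe should add to C3a' anti to the eclipsed lactone carbonyl on C7a', so that the formyl group stays cis to C1'.

Step 14
Reactants: 20 α-phenylseleno aldehyde
Product: 21 β-hydroxy selenide (C3' is CH2OH)
Conditions: NaBH4, MeOH/THF, −20 °C
Reagents that add atoms: none
Why: Chemoselective borohydride reduction of the aldehyde; esters, lactone and selenide are untouched, and any acyl shift of the lactone to O–C3' is harmless because both isomers converge in step 15.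

Step 15
Reactants: 21 β-hydroxy selenide
Product: 24 butenolide B diester (lactone C1'(=O)–O–C3'H2, C7a'=C3a', C6'–OH free), via bridged selenoxide 22 (not isolated), via fused selenoxide 23 (not isolated)
Conditions: mCPBA (1.05 equiv), CH2Cl2, −78 °C; then DBU, −78 → 23 °C
Reagents that add atoms: none
Why: Selenide oxidation, base-mediated transesterification and selenoxide syn-elimination: the bridged selenoxide cannot eliminate towards C7a' because the alkene would be twisted out of the lactone, but the C3' alkoxide moves the acyl group from O–C6' to O–C3', and in the fused lactone C7a'–H is α to the carbonyl and syn to selenium, so elimination drains the equilibrium into butenolide B and frees the C6' hydroxyl.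

Step 16
Reactants: 24 butenolide B diester
Product: 25 C3 carboxylic acid
Conditions: CF3CO2H/CH2Cl2 (1:4), 0 → 23 °C
Reagents that add atoms: none
Why: Acidolysis of the tert-butyl ester with loss of isobutene; the methyl ester and the butenolide are stable.

Step 17
Reactants: 25 C3 carboxylic acid
Product: 27 bis-butenolide alcohol (lactone A closed, C1(=O)–O–C3H2), via hydroxy ester 26 (not isolated)
Conditions: BH3·SMe2, THF, 0 → 23 °C; MeOH; then TsOH·H2O (cat.), CH2Cl2, 23 °C
Reagents that add atoms: none
Why: Borane reduces the free carboxylic acid much faster than ester or lactone, and the resulting cis γ-hydroxy enoate lactonises on to the C1 methyl ester.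

Step 18
Reactants: 27 bis-butenolide alcohol; 28 butanal
Product: 31 silyl ether of the target (both Z-butylidene groups in place, C6'–OTBS), via tris-silyl bis-furan 29 (not isolated), via bis-aldol silyl ether 30 (not isolated)
Conditions: TBSOTf (3.5 equiv), Et3N, CH2Cl2, 0 °C; butanal, −78 → 0 °C; then DBU, 23 °C
Reagents that add atoms: tert-butyldimethylsilyl trifluoromethanesulfonate CC(C)(C)[Si](C)(C)OS(=O)(=O)C(F)(F)F
Why: Vinylogous Mukaiyama aldol then E1cB elimination: both butenolides are converted into 2-silyloxyfurans (the C6' hydroxyl is silylated at the same time), each adds butanal at its γ-carbon (C3, C3') with silyl transfer, and DBU expels silanolate through the γ-deprotonated dienolate to give the Z-alkenes, Z being favoured because the E isomer would press the propyl group against C4 or C4'.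

Step 19
Reactants: 31 silyl ether of the target
Product: 32 target CNP0289078.1
Conditions: HF·pyridine, THF/pyridine, 0 → 23 °C
Reagents that add atoms: none
Why: Fluoride-mediated cleavage of the silyl ether under buffered conditions that should leave the alkylidene butenolides intact.

**Compound list**

1 | bicyclo[2.2.2]oct-7-ene-2,3,5,6-tetracarboxylic dianhydride (meso, both anhydrides syn to the alkene) | O=C1[C@@H]2[C@H]3[C@@H]4C(=O)OC(=O)[C@@H]4[C@H](C=C3)[C@@H]2C(=O)O1 | starting material
2 | meso bicyclo[2.2.2]oct-7-ene-2,3,5,6-tetracarboxylic acid | OC(=O)[C@@H]1[C@H]2[C@H](C(=O)O)[C@H](C(=O)O)[C@H](C=C2)[C@@H]1C(=O)O | intermediate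
3 | N-iodosuccinimide | O=C1CCC(=O)N1I | starting material
4 | iodolactone triacid | OC(=O)[C@@H]1[C@H]2[C@@H]3C(=O)O[C@H]2[C@H](I)[C@@H]([C@H]3C(=O)O)[C@@H]1C(=O)O | intermediate
5 | C5/C7a cyclic anhydride with C3' mixed trifluoroacetic anhydride | O=C4[C@@H]1[C@H]2[C@@H]3C(=O)O[C@H]2[C@H](I)[C@@H]([C@H]3C(=O)OC(=O)C(F)(F)F)[C@@H]1C(=O)O4 | intermediate (not isolated)
6 | iodo bis-lactone acid | O=C4OC[C@@H]1[C@H]2[C@@H]3C(=O)O[C@H]2[C@H](I)[C@@H]([C@H]3C(=O)O)[C@@H]14 | intermediate
7 | bis-lactone acid | O=C4OC[C@@H]1[C@H]2[C@@H]3C(=O)O[C@H]2C[C@@H]([C@H]3C(=O)O)[C@@H]14 | intermediate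
8 | C3' acid chloride | O=C4OC[C@@H]1[C@H]2[C@@H]3C(=O)O[C@H]2C[C@@H]([C@H]3C(=O)Cl)[C@@H]14 | intermediate (not isolated)
9 | aldehyde bis-lactone | O=C4OC[C@@H]1[C@H]2[C@@H]3C(=O)O[C@H]2C[C@@H]([C@H]3C=O)[C@@H]14 | intermediate
10 | dimethyl acetal bis-lactone | O=C4OC[C@@H]1[C@H]2[C@@H]3C(=O)O[C@H]2C[C@@H]([C@H]3C(OC)OC)[C@@H]14 | intermediate
11 | sodium carboxylate of the C5 selenide | c5ccccc5[Se]C[C@@H]1[C@H]2[C@@H]3C(=O)O[C@H]2C[C@@H]([C@H]3C(OC)OC)[C@@H]1C(=O)[O-].[Na+] | intermediate (not isolated)
12 | selenide methyl ester | c5ccccc5[Se]C[C@@H]1[C@H]2[C@@H]3C(=O)O[C@H]2C[C@@H]([C@H]3C(OC)OC)[C@@H]1C(=O)OC | intermediate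
13 | tert-butyl acrylate | C=CC(=O)OC(C)(C)C | starting material
14 | diester (Giese adduct) | CC(C)(C)OC(=O)CCC[C@@H]1[C@H]2[C@@H]3C(=O)O[C@H]2C[C@@H]([C@H]3C(OC)OC)[C@@H]1C(=O)OC | intermediate
15 | β-keto ester (C3a epimers and enol) | CC(C)(C)OC(=O)C5CC[C@@H]1[C@H]2[C@@H]3C(=O)O[C@H]2C[C@@H]([C@H]3C(OC)OC)[C@@H]1C5=O | intermediate
16 | enol triflate | FC(F)(F)S(=O)(=O)OC5=C(C(=O)OC(C)(C)C)CC[C@@H]1[C@H]2[C@@H]3C(=O)O[C@H]2C[C@@H]([C@H]3C(OC)OC)[C@@H]15 | intermediate
17 | carbon monoxide | [C-]#[O+] | starting material
18 | ring A diester | COC(=O)C5=C(C(=O)OC(C)(C)C)CC[C@@H]1[C@H]2[C@@H]3C(=O)O[C@H]2C[C@@H]([C@H]3C(OC)OC)[C@@H]15 | intermediate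
19 | aldehyde diester | COC(=O)C5=C(C(=O)OC(C)(C)C)CC[C@@H]1[C@H]2[C@@H]3C(=O)O[C@H]2C[C@@H]([C@H]3C=O)[C@@H]15 | intermediate
20 | α-phenylseleno aldehyde | COC(=O)C5=C(C(=O)OC(C)(C)C)CC[C@@H]1[C@H]2[C@@H]3C(=O)O[C@H]2C[C@@H]([C@@]3([Se]c6ccccc6)C=O)[C@@H]15 | intermediate
21 | β-hydroxy selenide | COC(=O)C5=C(C(=O)OC(C)(C)C)CC[C@@H]1[C@H]2[C@@H]3C(=O)O[C@H]2C[C@@H]([C@@]3([Se]c6ccccc6)CO)[C@@H]15 | intermediate
22 | bridged-lactone selenoxide (Se epimers) | COC(=O)C5=C(C(=O)OC(C)(C)C)CC[C@@H]1[C@H]2[C@@H]3C(=O)O[C@H]2C[C@@H]([C@@]3([Se](=O)c6ccccc6)CO)[C@@H]15 | intermediate (not isolated)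
23 | fused-lactone selenoxide (Se epimers) | COC(=O)C5=C(C(=O)OC(C)(C)C)CC[C@@H]1[C@H]2[C@@H]3C(=O)OC[C@]3([Se](=O)c6ccccc6)[C@H](C[C@@H]2O)[C@@H]15 | intermediate (not isolated)
24 | butenolide B diester | COC(=O)C5=C(C(=O)OC(C)(C)C)CC[C@@H]1[C@H]2C3=C(COC3=O)[C@H](C[C@@H]2O)[C@@H]15 | intermediate
25 | C3 carboxylic acid | COC(=O)C5=C(C(=O)O)CC[C@@H]1[C@H]2C3=C(COC3=O)[C@H](C[C@@H]2O)[C@@H]15 | intermediate
26 | C3 hydroxymethyl ester | COC(=O)C5=C(CO)CC[C@@H]1[C@H]2C3=C(COC3=O)[C@H](C[C@@H]2O)[C@@H]15 | intermediate (not isolated)
27 | bis-butenolide alcohol | C1OC(=O)C2=C1CC[C@@H]1[C@H]3C4=C(COC4=O)[C@H](C[C@@H]3O)[C@H]21 | intermediate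
28 | butanal | CCCC=O | starting material
29 | tris-silyl bis(2-silyloxyfuran) | O1C=C2CC[C@@H]3[C@H]4C5=C(O[Si](C)(C)C(C)(C)C)OC=C5[C@H](C[C@@H]4O[Si](C)(C)C(C)(C)C)[C@@H]3C2=C1O[Si](C)(C)C(C)(C)C | intermediate (not isolated)
30 | bis-aldol tris-silyl ether (mixture at C3, C3' and both carbinol carbons) | CCCC(O[Si](C)(C)C(C)(C)C)C1OC(=O)C2=C1CC[C@@H]1[C@H]3C4=C(C(OC4=O)C(CCC)O[Si](C)(C)C(C)(C)C)[C@H](C[C@@H]3O[Si](C)(C)C(C)(C)C)[C@H]21 | intermediate (not isolated)
31 | C6' tert-butyldimethylsilyl ether of the target | CCC/C=C1\OC(=O)C2=C1CC[C@@H]1[C@H]3C4=C(/C(=C/CCC)OC4=O)[C@H](C[C@@H]3O[Si](C)(C)C(C)(C)C)[C@H]21 | intermediate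
32 | CNP0289078.1 | CCC/C=C1\OC(=O)C2=C1CC[C@@H]1[C@H]3C4=C(/C(=C/CCC)OC4=O)[C@H](C[C@@H]3O)[C@H]21 | target

**Count and risks**

Total step count: 19. Longest linear sequence: 19 steps (from 1 to 32; 3, 13, 17 and 28 are purchased inputs).

Steps most likely to fail:

Step 2. The catalyst may fail to choose between the enantiotopic carboxyl pairs, or be inhibited by the polyacid, so that the lactone forms with low enantiomeric purity. The fallback moves the symmetry-breaking to a known anhydride alcoholysis. From dianhydride 1, quinine-mediated methanolysis (MeOH, PhMe/CCl4, −55 °C) should open each anhydride in the same enantiotopic sense and give the C2-symmetric bis(hemiester) F1, with the second opening raising the optical purity of the C2 product. Its two free acids are homotopic, so classical iodolactonisation (I2, KI, NaHCO3, H2O/THF) should give one iodolactone diester acid F2 whichever acid closes. Acid hydrolysis of the two methyl esters (2 M HCl, dioxane, 70 °C) returns to 4.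

Step 3. Hydride delivery may discriminate poorly between the C5 and C7a carbonyls, or prefer the iodine-flanked one. The fallback replaces substrate control by reagent control and a chemoselective borane reduction. From 4, (CF3CO)2O followed by a brief cold aqueous work-up should give the anhydride acid F3. Cinchona-alkaloid-mediated methanolysis (quinine or quinidine, whichever is matched to attack at C7a) should give the C7a methyl ester diacid F4. BH3·SMe2 then reduces the two free acids (C5 and C3') but neither ester nor lactone, and the C5 alcohol closes on the C7a ester to give the hydroxy iodo bis-lactone F5. Bu3SnH removes the iodine to give the hydroxy bis-lactone F6, which is kept under neutral conditions and oxidised without delay (Dess–Martin periodinane) to rejoin the route at 9.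

Step 18. The twofold aldol may stall after one addition, butanal may self-condense, or the elimination may give E/Z mixtures at one of the two alkenes. The fallback makes the C=C bonds by Wittig olefination. From 27, silylation as in step 18 gives 29, which is brominated at both furan γ-carbons (NBS, −78 °C) to the bis(γ-bromobutenolide) silyl ether F7. PPh3 (MeCN, 50 °C) should give the bis-phosphonium dibromide F8, and Et3N with butanal should give 31 through the stabilised ylides; a trace of iodine under light equilibrates any E isomer to the more stable Z form.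

**Further compounds**

F1 | step 2 | C2-symmetric bis(hemiester): methyl esters on the C5 and C3' carboxyls, free acids on the C1' and C7a carboxyls | COC(=O)[C@@H]1[C@H]2[C@H](C(=O)O)[C@H](C(=O)OC)[C@H](C=C2)[C@@H]1C(=O)O
F2 | step 2 | iodolactone C5,C3'-dimethyl ester C7a acid | COC(=O)[C@@H]1[C@H]2[C@@H]3C(=O)O[C@H]2[C@H](I)[C@@H]([C@H]3C(=O)OC)[C@@H]1C(=O)O
F3 | step 3 | iodolactone C5/C7a cyclic anhydride C3' acid | O=C4[C@@H]1[C@H]2[C@@H]3C(=O)O[C@H]2[C@H](I)[C@@H]([C@H]3C(=O)O)[C@@H]1C(=O)O4
F4 | step 3 | iodolactone C7a methyl ester C5,C3'-diacid | OC(=O)[C@@H]1[C@H]2[C@@H]3C(=O)O[C@H]2[C@H](I)[C@@H]([C@H]3C(=O)O)[C@@H]1C(=O)OC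
F5 | step 3 | hydroxy iodo bis-lactone (C3' is CH2OH) | O=C4OC[C@@H]1[C@H]2[C@@H]3C(=O)O[C@H]2[C@H](I)[C@@H]([C@H]3CO)[C@@H]14
F6 | step 3 | hydroxy bis-lactone (C3' is CH2OH, C5' is CH2) | O=C4OC[C@@H]1[C@H]2[C@@H]3C(=O)O[C@H]2C[C@@H]([C@H]3CO)[C@@H]14
F7 | step 18 | bis(γ-bromobutenolide) C6' silyl ether (mixture at C3 and C3') | BrC1OC(=O)C2=C1CC[C@@H]1[C@H]3C4=C(C(Br)OC4=O)[C@H](C[C@@H]3O[Si](C)(C)C(C)(C)C)[C@H]21
F8 | step 18 | bis(triphenylphosphonium) dibromide C6' silyl ether | C1(OC(=O)C2=C1CC[C@@H]1[C@H]3C4=C(C(OC4=O)[P+](c5ccccc5)(c5ccccc5)c5ccccc5)[C@H](C[C@@H]3O[Si](C)(C)C(C)(C)C)[C@H]21)[P+](c6ccccc6)(c6ccccc6)c6ccccc6.[Br-].[Br-]
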